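## Structural features

The target is a ten-carbon chain (labelled C1–C10 from the esterified CH2O end) joined through an exocyclic C10=Cα double bond to a single γ-lactone ring (carbonyl carbon, Cα, Cβ, Cγ, ring oxygen). C1 carries an (E)-3-methylpent-2-enoate, C2=C3 is the Z alkene of a neryl unit, C6=C7 is E, and C8 is an (S)-acetoxy carbinol that is allylic to C6=C7 and separated from the ring by C9 and C10. In the ring, Cβ (S) bears a free hydroxyl and Cγ (R) a 2-methylprop-1-enyl group; these two stereocentres are adjacent and trans. The exocyclic alkene is E, with C9 cis to Cβ and trans to the carbonyl. C8 stands in a 1,5 relation to Cβ and has to be controlled on its own. Fragile points are the allylic Cγ–O ester bond (ionisable to a dimethylallyl-type cation), the alkylidene lactone as a Michael acceptor, the β-hydroxyl (elimination, acyl transfer), the Z alkene and the two conjugated esters (isomerisation); in addition the oxygens at C1, C8 and Cβ must end as three different functions. The real difficulty is to create Cβ, Cγ and the geometry of the trisubstituted C10=Cα alkene in one defined relation. The key step uses the array C10=Cα(C=O)–Cβ(O)–Cγ(O): Cγ is a homoallylic carbinol carbon with respect to C10=Cα, so the Cβ–Cγ bond is the one formed when an allylboronate with boron on C10, the carboxyl on Cα and an oxygen on Cβ adds to 3-methylbut-2-enal. A check of the chair model confirms that the boron-bearing carbon must be S (both carbon substituents outrank boron) and the enol ether Z.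

## Logic of the disconnections

21 is cut at the C1 O–acyl bond into 19 and 20. This removes the only acid-derived fragment and leaves a diol. The forward step must acylate the primary allylic hydroxyl and leave the ring hydroxyl, without isomerising the enoate.

19 is traced back through 18 and 17 to 16 by changing only O–Si and O–acyl bonds: the two free hydroxyls become silyl ethers and the C8 acetate becomes a triethylsilyl ether. The gain is three oxygens that can be told apart by the lability of their silyl groups. The forward steps must cleave the triethylsilyl ether alone, then the other two silyl ethers together, without base.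

16 is opened at the ring O–C(=O) bond to 15. This turns the ring into an open-chain hydroxy ester whose alkene geometry and two carbinols are already in place. The forward step must lactonise without ionising the allylic Cγ–O bond and without moving a silyl group.

15 is cut at the Cβ–Cγ bond into 12 and 13. This is the strategic cut: one bond carries both ring stereocentres and the alkene geometry, and the partners are an aldehyde and a boronate with a single controlling stereocentre. The forward step must transfer the C10 configuration faithfully through one chair and keep the enol ether geometry.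

12 is cut at the Cα–CH(O) bond and at the enol O–Si bond to 10, with methyl formate and a silyl triflate as the added pieces. This reduces the reagent to a simple β-boryl ester. The forward step must formylate an ester enolate that has boron on the neighbouring carbon and fix the enol oxygen cis to the ester.

10 is cut at the C10–B bond to 8 and 9. The stereocentre then comes from a catalyst and a planar enoate. The forward step must be ligand-controlled despite the C8 centre two atoms away.

8 is cut at the C10=Cα double bond to 6 and 7. This leaves a terminal alkene and a commodity acrylate. The forward step must react only at the monosubstituted alkene.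

6 is cut at the O–Si bond and at the C8–C9 bond to 4 (through 5) and an allylborane. C8 becomes an aldehyde carbon. The forward step must add allyl to one face of a conjugated aldehyde.

4 is traced to 2 by removing the C8 oxygen (through 3), and 2 to 1 by removing the silyl group. The chain with its Z alkene is then a commercial terpene alcohol. The forward step must oxidise only the E methyl group of the terminal alkene.

## Other disconnections considered

Alternative 1: The cut is the ring O–Cγ bond. The (S)-β-hydroxy acid A1, which ends in a tertiary allylic methyl carbonate, would be ionised by zerovalent palladium (Pd(PPh3)4) to a π-allyl complex, and the carboxylate would close onto the near allyl terminus to give the hydroxy lactone A2.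
- In its favour: the closure has no real competitor (attack at the far terminus would need a seven-membered ring). Carboxylate capture of π-allyl palladium is an established reaction class, so on precedent this key step is the better of the two. A1 needs only one stereocentre.
- Against it here: A2 is only the ring. C10=Cα, C8 and the whole chain are still missing, and the alkylidene would have to be made afterwards on a β-oxygenated lactone, where neither E geometry nor freedom from β-elimination is assured. The trans relation rests on a carbinol biasing a π-allyl that can equilibrate, and on a product that can re-ionise, so it would be thermodynamic and not relayed.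
- Comparison: on structure, A2 covers two stereocentres and no alkene, whereas 15 covers two stereocentres, the alkene geometry and the full skeleton. On mechanism it is equal or better in precedent but controls less. On step economy it is worse, because ring and chain are made in separate lines and joined by a further step of uncertain geometry.

Alternative 2: The cut is the C8–C9 bond. The silyl ketene acetal A3 (a 3-ethenyl-2-silyloxy-4,5-dihydrofuran carrying the Cβ silyl ether and the Cγ alkenyl group) would add through its terminal vinyl carbon to the Si face of the enal A4, which already holds the pentenoate ester, under SiCl4 and a chiral bisphosphoramide, to give A5.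
- In its favour: it is the most convergent plan, since one bond joins two complete halves and only acetylation and desilylation remain. The ester is in place from the start, so no late selective acylation is needed; on this point it is better than the chosen plan. Conjugated aldehydes are the best substrates for this Lewis-base-activated aldol, so precedent is equal or better.
- Against it here: the alkylidene geometry would be decided by the conformation of the diene in A3 and not by a stereocentre, and the silyloxy group on Cβ presses against the conformer that leads to E. Attack at Cα competes with attack at the vinyl terminus. The catalyst must override a chiral nucleophile. A3 has to be made from a finished trans lactone by enolisation next to a β-leaving group.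
- Comparison: on structure it sets one stereocentre and one alkene in the coupling, against two stereocentres and one alkene in the chosen step. On mechanism it is better precedented but weaker in geometric control. On step economy its longest linear sequence would be shorter than the thirteen steps of the chosen plan, and it is the better plan on that count.

Alternative 3: The cut is the C9–C10 bond. Reductive decarboxylation of the N-acyloxyphthalimide A6 would give a primary radical at C9, which adds to the sulfur-bearing carbon of the α-(phenylsulfonylmethylidene) lactone A7; loss of a phenylsulfonyl radical would give A8.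
- In its favour: the conditions are neutral, all three stereocentres are set beforehand, the ester is already in place, and the polarity (nucleophilic radical, electron-poor acceptor) is matched. Radical addition–elimination on vinyl sulfones is a known reaction class, so precedent is equal to or better than that of the chosen step.
- Against it here: the C9 radical is homoallylic to C6=C7 through C8, and a 1,2-vinyl shift through a cyclopropylcarbinyl radical would lead to a more stable α-silyloxy radical and scramble the chain. The alkene geometry would be set under reversible sulfonyl-radical addition, so it is thermodynamic and uncertain next to the Cβ silyloxy group. Sulfonyl radicals can also isomerise the Z alkene at C2=C3.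
- Comparison: on structure it forms only the alkene, whereas the chosen step forms the alkene and two stereocentres. On mechanism it is less secure for this particular radical. On step economy it is about equal in total and better in convergence, since both A6 and A7 need several steps of their own.

Key step: step 8

Abbreviations: TBDPS = tert-butyldiphenylsilyl, TES = triethylsilyl, TBS = tert-butyldimethylsilyl, pin = pinacolato, Ipc = isopinocampheyl.

Assumption: in step 6 the (S,Rp) antipode of the ferrocenyl bisphosphine is taken to deliver boron to the face that gives (3S)-10; induction is ligand-controlled and both antipodes are commercial, so the mirror image is used if a trial on 8 shows the opposite sense.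

Step 1
Reactants: 1 nerol
Product: 2 tert-butyl{[(2Z)-3,7-dimethylocta-2,6-dien-1-yl]oxy}diphenylsilane
Conditions: TBDPSCl, imidazole, CH2Cl2, 0 to 23 °C
Reagents that add atoms: tert-butyl(chloro)diphenylsilane, CC(C)(C)[Si](Cl)(c1ccccc1)c1ccccc1
Why: Silylation of a primary alcohol; the robust TBDPS ether is chosen because it must survive oxidation, strong base and mild acid and still be distinguishable from a triethylsilyl ether.

Step 2
Reactants: 2 tert-butyl{[(2Z)-3,7-dimethylocta-2,6-dien-1-yl]oxy}diphenylsilane
Product: 4 (2E,6Z)-8-(TBDPS-oxy)-2,6-dimethylocta-2,6-dienal, via allylic alcohol 3 (not isolated)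
Conditions: SeO2 (0.1 equiv), tBuOOH, salicylic acid (cat.), CH2Cl2, 23 °C; then MnO2, CH2Cl2, 23 °C
Reagents that add atoms: tert-butyl hydroperoxide, CC(C)(C)OO
Why: Selenium dioxide allylic oxidation (ene reaction then 2,3-sigmatropic shift) attacks the E methyl group of the more electron-rich terminal alkene and gives the E allylic alcohol, since the C2=C3 alkene is deactivated by its allylic silyloxy group; MnO2 then takes alcohol and any aldehyde already formed to the single enal.

Step 3
Reactants: 4 (2E,6Z)-8-(TBDPS-oxy)-2,6-dimethylocta-2,6-dienal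
Product: 5 (4S,5E,9Z)-11-(TBDPS-oxy)-5,9-dimethylundeca-1,5,9-trien-4-ol
Conditions: (−)-Ipc2B(allyl) (from (+)-α-pinene), Et2O, −78 °C; then NaOH, H2O2, 23 °C
Reagents that add atoms: (−)-B-allyldiisopinocampheylborane, C=CCB([C@@H]1C[C@@H]2C[C@H]([C@H]1C)C2(C)C)[C@@H]1C[C@@H]2C[C@H]([C@H]1C)C2(C)C
Why: Brown allylboration; the allyl group is delivered through a six-membered chair to the Si face of the conjugated aldehyde, the same sense in which this reagent gives the S alcohol from benzaldehyde, and this sets (S)-C8, while enals react only at the carbonyl carbon.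

Step 4
Reactants: 5 (4S,5E,9Z)-11-(TBDPS-oxy)-5,9-dimethylundeca-1,5,9-trien-4-ol
Product: 6 (4S,5E,9Z)-11-(TBDPS-oxy)-5,9-dimethyl-4-(TES-oxy)undeca-1,5,9-triene
Conditions: TESCl, imidazole, DMAP (cat.), CH2Cl2, 0 °C
Reagents that add atoms: chlorotriethylsilane, CC[Si](Cl)(CC)CC
Why: Silylation of a secondary allylic alcohol; an acetate could not survive the later amide base, and the TES ether is the one silyl group that can later be removed beside the other two.

Step 5
Reactants: 6 (4S,5E,9Z)-11-(TBDPS-oxy)-5,9-dimethyl-4-(TES-oxy)undeca-1,5,9-triene; 7 methyl acrylate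
Product: 8 methyl (2E,5S,6E,10Z)-12-(TBDPS-oxy)-6,10-dimethyl-5-(TES-oxy)dodeca-2,6,10-trienoate
Conditions: second-generation Hoveyda–Grubbs catalyst (5 mol%), 7 (5 equiv), CH2Cl2, 40 °C
Reagents that add atoms: none
Why: Olefin cross-metathesis of a terminal alkene with an acrylate; the two trisubstituted alkenes are too hindered to enter the cycle, and the conjugated product should form as the E isomer.

Step 6
Reactants: 8 methyl (2E,5S,6E,10Z)-12-(TBDPS-oxy)-6,10-dimethyl-5-(TES-oxy)dodeca-2,6,10-trienoate; 9 bis(pinacolato)diboron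
Product: 10 methyl (3S,5S,6E,10Z)-12-(TBDPS-oxy)-6,10-dimethyl-3-(4,4,5,5-tetramethyl-1,3,2-dioxaborolan-2-yl)-5-(TES-oxy)dodeca-6,10-dienoate
Conditions: CuCl (3 mol%), NaOtBu (6 mol%), (S)-1-[(Rp)-2-(diphenylphosphino)ferrocenyl]ethyldicyclohexylphosphine (4 mol%), MeOH (2 equiv), THF, 23 °C
Reagents that add atoms: none
Why: Copper-catalysed asymmetric conjugate borylation of an α,β-unsaturated ester; a phosphine-bound Cu–Bpin species adds to the enoate and methanol protonates the copper enolate, so the ligand and not the remote C8 centre selects the face and sets (S)-C10, and the unactivated alkenes do not react.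

Step 7
Reactants: 10 methyl (3S,5S,6E,10Z)-12-(TBDPS-oxy)-6,10-dimethyl-3-(4,4,5,5-tetramethyl-1,3,2-dioxaborolan-2-yl)-5-(TES-oxy)dodeca-6,10-dienoate
Product: 12 methyl (2Z)-3-(TBS-oxy)-2-[(1S,3S,4E,8Z)-10-(TBDPS-oxy)-4,8-dimethyl-1-(4,4,5,5-tetramethyl-1,3,2-dioxaborolan-2-yl)-3-(TES-oxy)deca-4,8-dien-1-yl]prop-2-enoate, via lithium formyl-ester enolate 11 (not isolated)
Conditions: LiN(iPr)2 (2.1 equiv), THF, −78 °C; HCO2Me (3 equiv), −78 to −20 °C; TBSOTf (3.2 equiv), −78 to 0 °C
Reagents that add atoms: methyl formate, COC=O; tert-butyldimethylsilyl trifluoromethanesulfonate, CC(C)(C)[Si](C)(C)OS(=O)(=O)C(F)(F)F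
Why: Crossed Claisen formylation of the ester lithium enolate followed by O-silylation; the formyl ester is held as a lithium chelate with the new oxygen cis to the ester carbonyl, and the fast silyl triflate traps that geometry as the Z enol ether. Trapping in the same flask avoids handling the free formyl ester, which is at once an aldehyde and an allylboronate.

Step 8
Reactants: 12 methyl (2Z)-3-(TBS-oxy)-2-[(1S,3S,4E,8Z)-10-(TBDPS-oxy)-4,8-dimethyl-1-(4,4,5,5-tetramethyl-1,3,2-dioxaborolan-2-yl)-3-(TES-oxy)deca-4,8-dien-1-yl]prop-2-enoate; 13 3-methylbut-2-enal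
Product: 15 methyl (2E,5S,6E,10Z)-2-[(1S,2R)-1-(TBS-oxy)-2-hydroxy-4-methylpent-3-en-1-yl]-12-(TBDPS-oxy)-6,10-dimethyl-5-(TES-oxy)dodeca-2,6,10-trienoate, via borate ester 14 (not isolated)
Conditions: 13 (3 equiv), toluene (1 M), 4 Å molecular sieves, 85 °C; then pH 7 phosphate buffer, 23 °C
Reagents that add atoms: none
Why: Proposed new method: the boron of 12 binds the aldehyde oxygen of 13 and the allyl unit is passed on through a closed six-membered chair (B, O, carbonyl C, Cβ, Cα, C10) in which Cβ attacks the carbonyl carbon while the C10–B bond breaks and C10=Cα forms, and neutral hydrolysis of borate 14 then frees the Cγ hydroxyl; the closest known reaction types are the additions of 2-alkoxycarbonyl allylboronates to aldehydes (the usual entry to α-methylene and α-alkylidene γ-lactones) and the additions of α-chiral γ-alkoxyallylboronates that give anti 1,2-diol monoethers, and the union of both features in one reagent is what is new. No ring of the molecule is closed; the six-membered array exists only in the transition state and the lactone is formed in step 9. Cβ and Cγ are set relative to each other by the chair: the silyloxy group, which is trans to C10 on the enol ether, and the alkenyl group of the aldehyde both sit equatorial, which gives the anti (later trans) relation. Their absolute sense is relayed from (S)-C10, because only the chair with the C9 chain axial is used. The same axial placement puts C9 cis to Cβ in the new alkene, that is the E alkylidene. The selectivity that matters is therefore axial against equatorial C9, and the substrate itself secures it: an equatorial chain would eclipse the ester on Cα (A(1,2) strain) and meet the pinacol methyls. The ester makes the reagent a poor nucleophile and the enol ether oxygen compensates only in part, hence the heating; acid catalysts are avoided at first because of the enol and triethylsilyl ethers, and the enal is expected to react only at its carbonyl carbon.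

Step 9
Reactants: 15 methyl (2E,5S,6E,10Z)-2-[(1S,2R)-1-(TBS-oxy)-2-hydroxy-4-methylpent-3-en-1-yl]-12-(TBDPS-oxy)-6,10-dimethyl-5-(TES-oxy)dodeca-2,6,10-trienoate
Product: 16 (3E,4S,5R)-4-(TBS-oxy)-3-[(3S,4E,8Z)-10-(TBDPS-oxy)-4,8-dimethyl-3-(TES-oxy)deca-4,8-dien-1-ylidene]-5-(2-methylprop-1-en-1-yl)oxolan-2-one
Conditions: pyridinium p-toluenesulfonate (0.2 equiv), toluene, 4 Å molecular sieves, 50 °C
Reagents that add atoms: none
Why: Acid-catalysed lactonisation (intramolecular transesterification, 5-exo-trig at the ester carbonyl); the carboxyl sits on Cα itself, so closure does not depend on the alkene geometry, and the weak acid in an aprotic solvent should leave the silyl ethers and the allylic Cγ–O bond intact. Any 16 already formed in step 8 simply joins this material.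

Step 10
Reactants: 16 (3E,4S,5R)-4-(TBS-oxy)-3-[(3S,4E,8Z)-10-(TBDPS-oxy)-4,8-dimethyl-3-(TES-oxy)deca-4,8-dien-1-ylidene]-5-(2-methylprop-1-en-1-yl)oxolan-2-one
Product: 17 (3E,4S,5R)-4-(TBS-oxy)-3-[(3S,4E,8Z)-10-(TBDPS-oxy)-3-hydroxy-4,8-dimethyldeca-4,8-dien-1-ylidene]-5-(2-methylprop-1-en-1-yl)oxolan-2-one
Conditions: pyridinium p-toluenesulfonate (0.2 equiv), MeOH/CH2Cl2 (1:1), 0 °C
Reagents that add atoms: none
Why: Acid-catalysed methanolysis of a silyl ether; the secondary TES ether is cleaved far faster than the hindered secondary TBS ether or the primary TBDPS ether, and the E alkene keeps the freed C8 hydroxyl away from the lactone carbonyl.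

Step 11
Reactants: 17 (3E,4S,5R)-4-(TBS-oxy)-3-[(3S,4E,8Z)-10-(TBDPS-oxy)-3-hydroxy-4,8-dimethyldeca-4,8-dien-1-ylidene]-5-(2-methylprop-1-en-1-yl)oxolan-2-one
Product: 18 (3S,4E,8Z)-1-[(3E,4S,5R)-4-(TBS-oxy)-5-(2-methylprop-1-en-1-yl)-2-oxooxolan-3-ylidene]-10-(TBDPS-oxy)-4,8-dimethyldeca-4,8-dien-3-yl acetate
Conditions: Ac2O, pyridine, DMAP (cat.), CH2Cl2, 0 to 23 °C
Reagents that add atoms: acetic anhydride, CC(=O)OC(C)=O
Why: Acylation of the only free hydroxyl; the C–O bond at C8 is not touched, so the configuration is retained.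

Step 12
Reactants: 18 (3S,4E,8Z)-1-[(3E,4S,5R)-4-(TBS-oxy)-5-(2-methylprop-1-en-1-yl)-2-oxooxolan-3-ylidene]-10-(TBDPS-oxy)-4,8-dimethyldeca-4,8-dien-3-yl acetate
Product: 19 (3S,4E,8Z)-10-hydroxy-1-[(3E,4S,5R)-4-hydroxy-5-(2-methylprop-1-en-1-yl)-2-oxooxolan-3-ylidene]-4,8-dimethyldeca-4,8-dien-3-yl acetate
Conditions: HF·pyridine, pyridine, THF, 0 to 23 °C
Reagents that add atoms: none
Why: Fluoride desilylation under buffered, non-basic conditions removes both remaining silyl ethers; no alkoxide is formed, so acetyl migration, conjugate addition to the alkylidene lactone and elimination are not expected.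

Step 13
Reactants: 19 (3S,4E,8Z)-10-hydroxy-1-[(3E,4S,5R)-4-hydroxy-5-(2-methylprop-1-en-1-yl)-2-oxooxolan-3-ylidene]-4,8-dimethyldeca-4,8-dien-3-yl acetate; 20 (2E)-3-methylpent-2-enoic acid
Product: 21 (2Z,6E,8S)-8-acetoxy-10-[(3E,4S,5R)-4-hydroxy-5-(2-methylprop-1-en-1-yl)-2-oxooxolan-3-ylidene]-3,7-dimethyldeca-2,6-dien-1-yl (2E)-3-methylpent-2-enoate
Conditions: PPh3 (1.2 equiv), diisopropyl azodicarboxylate (1.2 equiv), 20 (1.2 equiv), THF, −20 to 0 °C
Reagents that add atoms: none
Why: Mitsunobu esterification; the phosphonium activates the unhindered primary allylic alcohol in preference to the hindered ring hydroxyl and the carboxylate displaces it at C1. The acid is never turned into an acylating agent, so γ-deprotonation and isomerisation of the enoate are avoided.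

Compound list

1 | nerol, (2Z)-3,7-dimethylocta-2,6-dien-1-ol | CC(C)=CCC/C(C)=C\CO | starting material
2 | tert-butyl{[(2Z)-3,7-dimethylocta-2,6-dien-1-yl]oxy}diphenylsilane | CC(C)=CCC/C(C)=C\CO[Si](c1ccccc1)(c1ccccc1)C(C)(C)C | intermediate
3 | (2E,6Z)-8-(TBDPS-oxy)-2,6-dimethylocta-2,6-dien-1-ol (not isolated) | CC(C)(C)[Si](c1ccccc1)(c1ccccc1)OC/C=C(/C)CC/C=C(\C)CO | intermediate
4 | (2E,6Z)-8-(TBDPS-oxy)-2,6-dimethylocta-2,6-dienal | CC(C)(C)[Si](c1ccccc1)(c1ccccc1)OC/C=C(/C)CC/C=C(\C)C=O | intermediate
5 | (4S,5E,9Z)-11-(TBDPS-oxy)-5,9-dimethylundeca-1,5,9-trien-4-ol | CC(C)(C)[Si](c1ccccc1)(c1ccccc1)OC/C=C(/C)CC/C=C(\C)[C@@H](O)CC=C | intermediate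
6 | (4S,5E,9Z)-11-(TBDPS-oxy)-5,9-dimethyl-4-(TES-oxy)undeca-1,5,9-triene | CC(C)(C)[Si](c1ccccc1)(c1ccccc1)OC/C=C(/C)CC/C=C(\C)[C@@H](O[Si](CC)(CC)CC)CC=C | intermediate
7 | methyl acrylate | C=CC(=O)OC | starting material
8 | methyl (2E,5S,6E,10Z)-12-(TBDPS-oxy)-6,10-dimethyl-5-(TES-oxy)dodeca-2,6,10-trienoate | CC(C)(C)[Si](c1ccccc1)(c1ccccc1)OC/C=C(/C)CC/C=C(\C)[C@@H](O[Si](CC)(CC)CC)C/C=C/C(=O)OC | intermediate
9 | bis(pinacolato)diboron | CC1(C)OB(OC1(C)C)B1OC(C)(C)C(C)(C)O1 | starting material
10 | methyl (3S,5S,6E,10Z)-12-(TBDPS-oxy)-6,10-dimethyl-3-(4,4,5,5-tetramethyl-1,3,2-dioxaborolan-2-yl)-5-(TES-oxy)dodeca-6,10-dienoate | CC(C)(C)[Si](c1ccccc1)(c1ccccc1)OC/C=C(/C)CC/C=C(\C)[C@@H](O[Si](CC)(CC)CC)C[C@H](B1OC(C)(C)C(C)(C)O1)CC(=O)OC | intermediate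
11 | lithium (Z)-enolate of the 2-formyl derivative of 10 (not isolated) | CC(C)(C)[Si](c1ccccc1)(c1ccccc1)OC/C=C(/C)CC/C=C(\C)[C@@H](O[Si](CC)(CC)CC)C[C@H](B1OC(C)(C)C(C)(C)O1)/C(C(=O)OC)=C/[O-].[Li+] | intermediate
12 | methyl (2Z)-3-(TBS-oxy)-2-[(1S,3S,4E,8Z)-10-(TBDPS-oxy)-4,8-dimethyl-1-(4,4,5,5-tetramethyl-1,3,2-dioxaborolan-2-yl)-3-(TES-oxy)deca-4,8-dien-1-yl]prop-2-enoate | CC(C)(C)[Si](c1ccccc1)(c1ccccc1)OC/C=C(/C)CC/C=C(\C)[C@@H](O[Si](CC)(CC)CC)C[C@H](B1OC(C)(C)C(C)(C)O1)/C(C(=O)OC)=C/O[Si](C)(C)C(C)(C)C | intermediate
13 | 3-methylbut-2-enal | CC(C)=CC=O | starting material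
14 | O-(pinacolboryl) ester of 15 at the Cγ oxygen (not isolated) | CC(C)(C)[Si](c1ccccc1)(c1ccccc1)OC/C=C(/C)CC/C=C(\C)[C@@H](O[Si](CC)(CC)CC)C/C=C(/C(=O)OC)[C@H](O[Si](C)(C)C(C)(C)C)[C@H](OB1OC(C)(C)C(C)(C)O1)C=C(C)C | intermediate
15 | methyl (2E,5S,6E,10Z)-2-[(1S,2R)-1-(TBS-oxy)-2-hydroxy-4-methylpent-3-en-1-yl]-12-(TBDPS-oxy)-6,10-dimethyl-5-(TES-oxy)dodeca-2,6,10-trienoate | CC(C)(C)[Si](c1ccccc1)(c1ccccc1)OC/C=C(/C)CC/C=C(\C)[C@@H](O[Si](CC)(CC)CC)C/C=C(/C(=O)OC)[C@H](O[Si](C)(C)C(C)(C)C)[C@H](O)C=C(C)C | intermediate
16 | (3E,4S,5R)-4-(TBS-oxy)-3-[(3S,4E,8Z)-10-(TBDPS-oxy)-4,8-dimethyl-3-(TES-oxy)deca-4,8-dien-1-ylidene]-5-(2-methylprop-1-en-1-yl)oxolan-2-one | CC(C)(C)[Si](c1ccccc1)(c1ccccc1)OC/C=C(/C)CC/C=C(\C)[C@@H](O[Si](CC)(CC)CC)C/C=C1/C(=O)O[C@H](C=C(C)C)[C@H]1O[Si](C)(C)C(C)(C)C | intermediate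
17 | (3E,4S,5R)-4-(TBS-oxy)-3-[(3S,4E,8Z)-10-(TBDPS-oxy)-3-hydroxy-4,8-dimethyldeca-4,8-dien-1-ylidene]-5-(2-methylprop-1-en-1-yl)oxolan-2-one | CC(C)(C)[Si](c1ccccc1)(c1ccccc1)OC/C=C(/C)CC/C=C(\C)[C@@H](O)C/C=C1/C(=O)O[C@H](C=C(C)C)[C@H]1O[Si](C)(C)C(C)(C)C | intermediate
18 | (3S,4E,8Z)-1-[(3E,4S,5R)-4-(TBS-oxy)-5-(2-methylprop-1-en-1-yl)-2-oxooxolan-3-ylidene]-10-(TBDPS-oxy)-4,8-dimethyldeca-4,8-dien-3-yl acetate | CC(C)(C)[Si](c1ccccc1)(c1ccccc1)OC/C=C(/C)CC/C=C(\C)[C@@H](OC(C)=O)C/C=C1/C(=O)O[C@H](C=C(C)C)[C@H]1O[Si](C)(C)C(C)(C)C | intermediate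
19 | (3S,4E,8Z)-10-hydroxy-1-[(3E,4S,5R)-4-hydroxy-5-(2-methylprop-1-en-1-yl)-2-oxooxolan-3-ylidene]-4,8-dimethyldeca-4,8-dien-3-yl acetate | OC/C=C(/C)CC/C=C(\C)[C@@H](OC(C)=O)C/C=C1/C(=O)O[C@H](C=C(C)C)[C@H]1O | intermediate
20 | (2E)-3-methylpent-2-enoic acid | CC/C(C)=C/C(=O)O | starting material
21 | (2Z,6E,8S)-8-acetoxy-10-[(3E,4S,5R)-4-hydroxy-5-(2-methylprop-1-en-1-yl)-2-oxooxolan-3-ylidene]-3,7-dimethyldeca-2,6-dien-1-yl (2E)-3-methylpent-2-enoate (CNP0168501.1) | CC/C(C)=C/C(=O)OC/C=C(/C)CC/C=C(\C)[C@H](C/C=C1/C(=O)O[C@H](C=C(C)C)[C@H]1O)OC(C)=O | target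

Total step count: 13. Longest linear sequence: 13 steps (1 to 21); all other components are commercial.

Least certain steps

Step 8 (key step, proposed new method). The most likely failure is sluggish allyl transfer, because Cβ is at once the nucleophilic terminus of the allylboronate and the β-carbon of an acrylate, so prolonged heating may be needed and may cost the enol silyl group. The second risk is leakage through the chair with C9 equatorial, which would give the Z alkylidene with both carbinols inverted. A Lewis acid such as Sc(OTf)3 could speed the reaction but may open the way to non-chair pathways and silyl loss. The fallback uses known chemistry, sets out from 6 and returns at 16: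
- 2-Deoxy-D-ribose is oxidised with bromine water to 2-deoxy-D-ribono-1,4-lactone F1, which already has the trans (4S,5R) arrangement of the ring.
- Both hydroxyls are silylated (TBSCl, imidazole) to the bis-silyl ether F2, and the primary silyl ether is cleaved selectively (CF3CO2H, H2O, THF, 0 °C) to the primary alcohol F3.
- Dess–Martin oxidation gives the lactone aldehyde F4, and a Wittig reaction with isopropylidenetriphenylphosphorane (from the phosphonium iodide and NaN(SiMe3)2, −78 °C) gives the 2-methylprop-1-enyl lactone F5.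
- α-Methylenation (LiN(iPr)2, Eschenmoser's salt; MeI; NaHCO3) gives the α-methylene lactone F6.
- Cross-metathesis of F6 with the terminal alkene of 6 (second-generation Hoveyda–Grubbs catalyst, 2,6-dichloro-1,4-benzoquinone, CH2Cl2, 40 °C) forms C10=Cα and returns to 16; this reaction type is known to favour the E alkylidene with α-methylene γ-lactones.
- This path gives up the relay of stereochemistry from boron but uses the chiral pool for Cβ and Cγ.

Step 7. What may go wrong is incomplete C-formylation (the amide base and methoxide also consume formate, and the Claisen step is reversible until the product is deprotonated) and partial loss of the chelate geometry during silylation, which would give some E enol ether and hence cis-lactone material later. The fallback changes the way the formyl carbon is introduced; it sets out from 10 and returns at 12: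
- The lithium enolate of 10 is treated with monomeric formaldehyde in an irreversible aldol to give the hydroxymethyl ester F7 (both C2 epimers).
- Dess–Martin oxidation gives the formyl ester, which rests as its hydrogen-bonded Z enol F8.
- F8 is silylated at once in the cold (TBSCl, imidazole, CH2Cl2, −20 °C) to 12, with the internal hydrogen bond fixing the geometry.

Step 2. Over-oxidation, incomplete conversion and some attack at the other allylic positions are the usual losses of selenium dioxide oxidations of terpenoid chains. The fallback builds the enal by cleavage and olefination; it sets out from 2 and returns at 4: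
- The terminal alkene is converted selectively (NBS, THF/H2O; then K2CO3, MeOH) into the epoxide F9.
- Periodic acid (H5IO6, THF/Et2O, 0 °C) cleaves F9 to the aldehyde F10.
- A Wittig reaction with 2-(triphenylphosphoranylidene)propanal (toluene, 90 °C) installs the E 2-methyl enal of 4.

Step 9. Even weak acid may trigger ionisation of the allylic Cγ–OH before ring closure, or 1,2-migration of the silyl group from the Cβ oxygen to the Cγ oxygen, which would block lactonisation. The fallback replaces transesterification by hydrolysis and carboxyl activation; it sets out from 15 and returns at 16: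
- Me3SnOH (1,2-dichloroethane, 70 °C) converts the methyl ester into the hydroxy acid F11 under neutral conditions.
- F11 is closed with EDC·HCl and a catalytic amount of DMAP (CH2Cl2, 0 °C).

Step 13. The risk is loss of chemoselectivity, that is activation of the ring hydroxyl once the primary alcohol is consumed, or allylic transposition during displacement at C1. The fallback separates the two hydroxyls by protecting groups and no longer relies on selectivity; it sets out from 18 and returns at 21:
- One equivalent of buffered fluoride (Bu4NF/AcOH, THF, 0 °C) removes the unhindered primary TBDPS ether first and gives the primary alcohol F12 with the ring silyl ether intact.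
- F12 is esterified with 20 (EDC·HCl, DMAP, CH2Cl2, 0 °C) to the silyl-protected target F13.
- HF·pyridine (pyridine, THF) removes the last silyl group to give 21.

Further compounds

F1 | step 8 | 2-deoxy-D-ribono-1,4-lactone, (4S,5R)-4-hydroxy-5-(hydroxymethyl)oxolan-2-one | C1C(=O)O[C@H](CO)[C@H]1O
F2 | step 8 | (4S,5R)-4-(tert-butyldimethylsilyloxy)-5-[(tert-butyldimethylsilyloxy)methyl]oxolan-2-one | C1C(=O)O[C@H](CO[Si](C)(C)C(C)(C)C)[C@H]1O[Si](C)(C)C(C)(C)C
F3 | step 8 | (4S,5R)-4-(tert-butyldimethylsilyloxy)-5-(hydroxymethyl)oxolan-2-one | C1C(=O)O[C@H](CO)[C@H]1O[Si](C)(C)C(C)(C)C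
F4 | step 8 | (2S,3S)-3-(tert-butyldimethylsilyloxy)-5-oxooxolane-2-carbaldehyde | C1C(=O)O[C@H](C=O)[C@H]1O[Si](C)(C)C(C)(C)C
F5 | step 8 | (4S,5R)-4-(tert-butyldimethylsilyloxy)-5-(2-methylprop-1-en-1-yl)oxolan-2-one | C1C(=O)O[C@H](C=C(C)C)[C@H]1O[Si](C)(C)C(C)(C)C
F6 | step 8 | (4S,5R)-4-(tert-butyldimethylsilyloxy)-3-methylidene-5-(2-methylprop-1-en-1-yl)oxolan-2-one | C=C1C(=O)O[C@H](C=C(C)C)[C@H]1O[Si](C)(C)C(C)(C)C
F7 | step 7 | methyl (3S,5S,6E,10Z)-12-(TBDPS-oxy)-2-(hydroxymethyl)-6,10-dimethyl-3-(4,4,5,5-tetramethyl-1,3,2-dioxaborolan-2-yl)-5-(TES-oxy)dodeca-6,10-dienoate (both C2 epimers) | CC(C)(C)[Si](c1ccccc1)(c1ccccc1)OC/C=C(/C)CC/C=C(\C)[C@@H](O[Si](CC)(CC)CC)C[C@H](B1OC(C)(C)C(C)(C)O1)C(CO)C(=O)OC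
F8 | step 7 | methyl (2Z)-3-hydroxy-2-[(1S,3S,4E,8Z)-10-(TBDPS-oxy)-4,8-dimethyl-1-(4,4,5,5-tetramethyl-1,3,2-dioxaborolan-2-yl)-3-(TES-oxy)deca-4,8-dien-1-yl]prop-2-enoate (enol form of the formyl ester) | CC(C)(C)[Si](c1ccccc1)(c1ccccc1)OC/C=C(/C)CC/C=C(\C)[C@@H](O[Si](CC)(CC)CC)C[C@H](B1OC(C)(C)C(C)(C)O1)/C(C(=O)OC)=C/O
F9 | step 2 | tert-butyl{[(2Z)-5-(3,3-dimethyloxiran-2-yl)-3-methylpent-2-en-1-yl]oxy}diphenylsilane (racemic at the epoxide) | CC1(C)OC1CC/C(C)=C\CO[Si](c1ccccc1)(c1ccccc1)C(C)(C)C
F10 | step 2 | (4Z)-6-(TBDPS-oxy)-4-methylhex-4-enal | O=CCC/C(C)=C\CO[Si](c1ccccc1)(c1ccccc1)C(C)(C)C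
F11 | step 9 | (2E,5S,6E,10Z)-2-[(1S,2R)-1-(TBS-oxy)-2-hydroxy-4-methylpent-3-en-1-yl]-12-(TBDPS-oxy)-6,10-dimethyl-5-(TES-oxy)dodeca-2,6,10-trienoic acid | CC(C)(C)[Si](c1ccccc1)(c1ccccc1)OC/C=C(/C)CC/C=C(\C)[C@@H](O[Si](CC)(CC)CC)C/C=C(/C(=O)O)[C@H](O[Si](C)(C)C(C)(C)C)[C@H](O)C=C(C)C
F12 | step 13 | (3S,4E,8Z)-1-[(3E,4S,5R)-4-(TBS-oxy)-5-(2-methylprop-1-en-1-yl)-2-oxooxolan-3-ylidene]-10-hydroxy-4,8-dimethyldeca-4,8-dien-3-yl acetate | OC/C=C(/C)CC/C=C(\C)[C@@H](OC(C)=O)C/C=C1/C(=O)O[C@H](C=C(C)C)[C@H]1O[Si](C)(C)C(C)(C)C
F13 | step 13 | (2Z,6E,8S)-8-acetoxy-10-[(3E,4S,5R)-4-(TBS-oxy)-5-(2-methylprop-1-en-1-yl)-2-oxooxolan-3-ylidene]-3,7-dimethyldeca-2,6-dien-1-yl (2E)-3-methylpent-2-enoate | CC/C(C)=C/C(=O)OC/C=C(/C)CC/C=C(\C)[C@@H](OC(C)=O)C/C=C1/C(=O)O[C@H](C=C(C)C)[C@H]1O[Si](C)(C)C(C)(C)C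
A1 | alternative 1 | (3S,4E)-3-hydroxy-6-(methoxycarbonyloxy)-6-methylhept-4-enoic acid | OC(=O)C[C@H](O)/C=C/C(C)(C)OC(=O)OC
A2 | alternative 1 | (4S,5R)-4-hydroxy-5-(2-methylprop-1-en-1-yl)oxolan-2-one | C1C(=O)O[C@H](C=C(C)C)[C@H]1O
A3 | alternative 2 | tert-butyl{[(4S,5R)-4-(tert-butyldimethylsilyloxy)-3-ethenyl-5-(2-methylprop-1-en-1-yl)-4,5-dihydrofuran-2-yl]oxy}dimethylsilane | C=CC1=C(O[Si](C)(C)C(C)(C)C)O[C@H](C=C(C)C)[C@H]1O[Si](C)(C)C(C)(C)C
A4 | alternative 2 | (2Z,6E)-3,7-dimethyl-8-oxoocta-2,6-dien-1-yl (2E)-3-methylpent-2-enoate | CC/C(C)=C/C(=O)OC/C=C(/C)CC/C=C(\C)C=O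
A5 | alternative 2 | (2Z,6E,8S)-10-[(3E,4S,5R)-4-(tert-butyldimethylsilyloxy)-5-(2-methylprop-1-en-1-yl)-2-oxooxolan-3-ylidene]-8-hydroxy-3,7-dimethyldeca-2,6-dien-1-yl (2E)-3-methylpent-2-enoate | CC/C(C)=C/C(=O)OC/C=C(/C)CC/C=C(\C)[C@H](C/C=C1/C(=O)O[C@H](C=C(C)C)[C@H]1O[Si](C)(C)C(C)(C)C)O
A6 | alternative 3 | 1,3-dioxoisoindolin-2-yl (3S,4E,8Z)-4,8-dimethyl-10-{[(2E)-3-methylpent-2-enoyl]oxy}-3-(triethylsilyloxy)deca-4,8-dienoate | CC/C(C)=C/C(=O)OC/C=C(/C)CC/C=C(\C)[C@@H](O[Si](CC)(CC)CC)CC(=O)ON1C(=O)c2ccccc2C1=O
A7 | alternative 3 | (4S,5R)-4-(tert-butyldimethylsilyloxy)-5-(2-methylprop-1-en-1-yl)-3-[(phenylsulfonyl)methylidene]oxolan-2-one (either alkene geometry) | O=S(=O)(c1ccccc1)C=C1C(=O)O[C@H](C=C(C)C)[C@H]1O[Si](C)(C)C(C)(C)C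
A8 | alternative 3 | (2Z,6E,8S)-10-[(3E,4S,5R)-4-(tert-butyldimethylsilyloxy)-5-(2-methylprop-1-en-1-yl)-2-oxooxolan-3-ylidene]-3,7-dimethyl-8-(triethylsilyloxy)deca-2,6-dien-1-yl (2E)-3-methylpent-2-enoate | CC/C(C)=C/C(=O)OC/C=C(/C)CC/C=C(\C)[C@@H](O[Si](CC)(CC)CC)C/C=C1/C(=O)O[C@H](C=C(C)C)[C@H]1O[Si](C)(C)C(C)(C)C
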